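**Strategy**

Ring A carries its two carbinol carbons, C3 and C4, side by side, so the ring is disconnected at the C3–C4 bond into an acyclic 1,6-dialdehyde. In this precursor the (E)-tetrasubstituted C5=C6 alkene and the C1 gem-dimethyl group hold the enal aldehyde (C4) next to the saturated aldehyde (C3). A chiral trivalent titanocene couples the two carbonyl carbons reductively; this single operation closes the six-membered ring and sets both stereocentres as the trans-(3R,4R) diol. The dialdehyde comes from ozonolysis of ethyl safranate; the ring ester is later extended to a C15 phosphonium salt and joined to a C25 polyenal assembled from pseudoionone and the C10 dialdehyde.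

Key step: step 2

**Assumptions**

- Atom labels follow carotenoid numbering (ring A: C1 gem-dimethyl, C3 and C4 carbinols, C5=C6 alkene, chain C7–C15; primed numbers for the acyclic half). TBS = tert-butyldimethylsilyl.
- Commercial ethyl safranate is used as the 1,3-diene isomer, freed from double-bond isomers by distillation if needed. Pseudoionone and phosphonate 8 are used as the geometric isomers drawn.
- Which antipode of (EBTHI)TiCl2 [ethylenebis(4,5,6,7-tetrahydro-1-indenyl)titanium dichloride] delivers the (3R,4R) diol cannot be predicted with confidence. It is to be fixed in a trial run; both antipodes are commercial.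
- The ethyl ester is kept at C7 through the key step. Flanked by the C5 methyl and C1, it is twisted out of conjugation, so it shields C5=C6 from ozone without turning the enal into an easily reduced ene-dicarbonyl.
- All polyene operations are run under argon in dim light.

**Route**

Step 1
Reactants: 1 ethyl safranate (ethyl 2,6,6-trimethylcyclohexa-1,3-diene-1-carboxylate)
Product: 3 ethyl (E)-3-methyl-2-(2-methyl-4-oxobutan-2-yl)-4-oxobut-2-enoate, via ozonide 2 (not isolated)
Conditions: O3 (1.0 equiv, Sudan Red 7B end-point), CH2Cl2, −78 °C; then PPh3, −78 °C → rt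
Reagents that add atoms: ozone, [O-][O+]=O
Why: Ozonolysis (Criegee mechanism) should cleave only the cis-disubstituted C3=C4 bond, because C5=C6 is tetrasubstituted, hindered by the gem-dimethyl group and inductively deactivated by the ester, and the ring geometry is carried over as the (E)-enal with C4 beside C1.

Step 2
Reactants: 3 ethyl (E)-3-methyl-2-(2-methyl-4-oxobutan-2-yl)-4-oxobut-2-enoate
Product: 4 ethyl (3R,4R)-3,4-dihydroxy-2,6,6-trimethylcyclohex-1-ene-1-carboxylate
Conditions: (R,R)-(EBTHI)TiCl2 (2.4 equiv), Zn dust, THF, rt, solution decanted from Zn; 3 added over 6 h (0.01 M), −30 → 0 °C; then aq. HCl (1 M), 0 °C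
Reagents that add atoms: none
Why: Proposed new method: each trivalent titanium centre binds an aldehyde oxygen and gives up one electron, the conjugated C4 aldehyde being reduced first to a titanium-bound allylic ketyl that attacks the titanium-activated C3 carbonyl carbon (or pairs with a C3 ketyl), so that the C3–C4 bond forms and a bis-titanium diolate results, which HCl cleaves to the diol. The closest known reaction type is the trans-selective reductive cyclisation of 1,6-dialdehydes to cyclohexane-1,2-diols by achiral trivalent titanocenes (Cp2TiCl, Cp2TiPh), and enantioselective intermolecular pinacol couplings with chiral titanium complexes support control by the ligand. Ring A closes in a 6-exo-trig mode, the oxygen of the attacked C3 carbonyl staying outside the new ring. The trans relation of C3 and C4 is set by the mutual repulsion of the two bulky titanium alkoxide groups, which sit anti and pseudo-equatorial in the half-chair transition state, and the absolute (3R,4R) sense by the C2-symmetric EBTHI ligand, which distinguishes the two faces of the C4 ketyl because the substrate has no stereocentre. The step needs reduction at C4 only, no intermolecular coupling and no other ring size: the twisted ester leaves C5=C6 intact, the alkene geometry places C4 beside C1, the gem-dimethyl group folds the C1–C2–C3 arm towards C4, closure at C6 or C5 would mean a four-membered or 5-endo ring, and slow addition at high dilution suppresses dimerisation.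

Step 3
Reactants: 4 ethyl (3R,4R)-3,4-dihydroxy-2,6,6-trimethylcyclohex-1-ene-1-carboxylate
Product: 5 ethyl (3R,4R)-3,4-bis(TBS-oxy)-2,6,6-trimethylcyclohex-1-ene-1-carboxylate
Conditions: TBSOTf (3 equiv), 2,6-lutidine (4 equiv), CH2Cl2, 0 °C → rt
Reagents that add atoms: tert-butyldimethylsilyl trifluoromethanesulfonate, CC(C)(C)[Si](C)(C)OS(=O)(=O)C(F)(F)F
Why: Silyl triflate silylation should cap both secondary alcohols, including the hindered allylic one, without touching C3 or C4, and the ethers withstand the hydride, base and ylide steps that follow.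

Step 4
Reactants: 5 ethyl (3R,4R)-3,4-bis(TBS-oxy)-2,6,6-trimethylcyclohex-1-ene-1-carboxylate
Product: 6 [(3R,4R)-3,4-bis(TBS-oxy)-2,6,6-trimethylcyclohex-1-en-1-yl]methanol
Conditions: i-Bu2AlH (3 equiv), CH2Cl2, −78 → 0 °C; aq. KNaC4H4O6 work-up
Reagents that add atoms: none
Why: Hydride reduction of the hindered ester should stop cleanly at the primary allylic alcohol, silyl ethers being inert to i-Bu2AlH.

Step 5
Reactants: 6 [(3R,4R)-3,4-bis(TBS-oxy)-2,6,6-trimethylcyclohex-1-en-1-yl]methanol
Product: 7 (3R,4R)-3,4-bis(TBS-oxy)-2,6,6-trimethylcyclohex-1-ene-1-carbaldehyde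
Conditions: Pr4N[RuO4] (5 mol %), N-methylmorpholine N-oxide, 4 Å molecular sieves, CH2Cl2, rt
Reagents that add atoms: none
Why: Ley–Griffith oxidation should convert the primary allylic alcohol into the C7 aldehyde under neutral conditions, and the aldehyde has no α-hydrogen to epimerise or enolise.

Step 6
Reactants: 7 (3R,4R)-3,4-bis(TBS-oxy)-2,6,6-trimethylcyclohex-1-ene-1-carbaldehyde; 8 ethyl (2E)-4-(diethoxyphosphoryl)-3-methylbut-2-enoate
Product: 9 ethyl (2E,4E)-5-[(3R,4R)-3,4-bis(TBS-oxy)-2,6,6-trimethylcyclohex-1-en-1-yl]-3-methylpenta-2,4-dienoate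
Conditions: 8 (1.5 equiv), LiN(SiMe3)2 (1.4 equiv), THF/DMPU, −78 °C; then 7, −78 → 0 °C
Reagents that add atoms: none
Why: Horner–Wadsworth–Emmons olefination, in which the preformed phosphonate carbanion (no free amide base) adds to the aldehyde and eliminates diethyl phosphate, should give the (E)-C7=C8 bond, with the (E)-C9=C10 bond coming from the reagent and any 9Z ester removed by chromatography at this stage.

Step 7
Reactants: 9 ethyl (2E,4E)-5-[(3R,4R)-3,4-bis(TBS-oxy)-2,6,6-trimethylcyclohex-1-en-1-yl]-3-methylpenta-2,4-dienoate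
Product: 10 (2E,4E)-5-[(3R,4R)-3,4-bis(TBS-oxy)-2,6,6-trimethylcyclohex-1-en-1-yl]-3-methylpenta-2,4-dien-1-ol
Conditions: i-Bu2AlH (2.5 equiv), CH2Cl2, −78 °C; aq. KNaC4H4O6 work-up
Reagents that add atoms: none
Why: 1,2-Reduction of the dienoate by i-Bu2AlH should give the C15 allylic alcohol without touching the alkene geometry or the silyl ethers.

Step 8
Reactants: 10 (2E,4E)-5-[(3R,4R)-3,4-bis(TBS-oxy)-2,6,6-trimethylcyclohex-1-en-1-yl]-3-methylpenta-2,4-dien-1-ol
Product: 12 {(2E,4E)-5-[(3R,4R)-3,4-bis(TBS-oxy)-2,6,6-trimethylcyclohex-1-en-1-yl]-3-methylpenta-2,4-dien-1-yl}triphenylphosphonium bromide, via allylic bromide 11 (not isolated)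
Conditions: CBr4 (1.2 equiv), PPh3 (1.2 equiv), CH2Cl2, −20 °C; then PPh3 (1.5 equiv), 0 °C → rt; precipitation from Et2O
Reagents that add atoms: triphenylphosphine, c1ccc(cc1)P(c1ccccc1)c1ccccc1; carbon tetrabromide, BrC(Br)(Br)Br
Why: Appel bromination under neutral conditions followed by SN2 capture of the reactive primary allylic bromide by PPh3 should give the phosphonium salt while avoiding the acid that would ionise the allylic C4 silyl ether.

Step 9
Reactants: 13 pseudoionone ((3E,5E)-6,10-dimethylundeca-3,5,9-trien-2-one)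
Product: 14 (4E,6E)-3,7,11-trimethyldodeca-1,4,6,10-tetraen-3-ol (racemic)
Conditions: CH2=CHMgBr (1.3 equiv), THF, −20 → 0 °C; then aq. NH4Cl
Reagents that add atoms: vinylmagnesium bromide, C=C[Mg]Br
Why: Grignard 1,2-addition to the dienone carbonyl should give the tertiary vinyl carbinol, whose stereocentre is of no consequence because the next step destroys it.

Step 10
Reactants: 14 (4E,6E)-3,7,11-trimethyldodeca-1,4,6,10-tetraen-3-ol
Product: 15 [(2E,4E,6E)-3,7,11-trimethyldodeca-2,4,6,10-tetraen-1-yl]triphenylphosphonium bromide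
Conditions: PPh3·HBr (1.05 equiv), MeOH, rt; crystallisation
Reagents that add atoms: triphenylphosphine hydrobromide, [Br-].c1ccc(cc1)[PH+](c1ccccc1)c1ccccc1
Why: Acid-promoted ionisation to the delocalised allylic cation and capture by PPh3 at the unhindered primary terminus (SN1′ allylic transposition) should give the conjugated (E)-configured C15 salt, the isolated C1′=C2′ alkene being inert under these conditions.

Step 11
Reactants: 15 [(2E,4E,6E)-3,7,11-trimethyldodeca-2,4,6,10-tetraen-1-yl]triphenylphosphonium bromide; 16 (2E,4E,6E)-2,7-dimethylocta-2,4,6-trienedial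
Product: 17 (2E,4E,6E,8E,10E,12E,14E)-2,7,11,15,19-pentamethylicosa-2,4,6,8,10,12,14,18-octaenal
Conditions: 16 (2 equiv), NaOMe (1.1 equiv), CH2Cl2/MeOH, −10 °C → rt, 15 added slowly; then heptane, 80 °C
Reagents that add atoms: none
Why: Wittig olefination with the dialdehyde in excess should stop at the mono-adduct, whose remaining aldehyde is a less electrophilic extended polyenal, and the hindered Z isomer at the new C11′=C12′ bond should revert to E on heating.

Step 12
Reactants: 12 {(2E,4E)-5-[(3R,4R)-3,4-bis(TBS-oxy)-2,6,6-trimethylcyclohex-1-en-1-yl]-3-methylpenta-2,4-dien-1-yl}triphenylphosphonium bromide; 17 (2E,4E,6E,8E,10E,12E,14E)-2,7,11,15,19-pentamethylicosa-2,4,6,8,10,12,14,18-octaenal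
Product: 18 (3R,4R)-3,4-bis(TBS-oxy)-β,ψ-carotene (all-E)
Conditions: NaOMe (1.2 equiv), CH2Cl2/MeOH, −10 °C → rt; then heptane, 80 °C
Reagents that add atoms: none
Why: Wittig olefination of the C25 polyenal with the ylide of 12, generated in a protic medium in the presence of the aldehyde, should form the C11=C12 bond and complete the C40 chain, with thermal Z → E equilibration of the new hindered bond and no effect on C3, C4 or the silyl ethers.

Step 13
Reactants: 18 (3R,4R)-3,4-bis(TBS-oxy)-β,ψ-carotene
Product: 19 (3R,4R)-β,ψ-carotene-3,4-diol (all-E), the target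
Conditions: Bu4NF (4 equiv), THF, rt → 40 °C
Reagents that add atoms: none
Why: Fluoride-induced desilylation, driven by the strong Si–F bond, should free both hydroxyl groups under non-acidic conditions that do not ionise the allylic C4 carbinol or disturb the polyene.

**Compound list**

1 | ethyl safranate, ethyl 2,6,6-trimethylcyclohexa-1,3-diene-1-carboxylate | CCOC(=O)C1=C(C)C=CCC1(C)C | starting material
2 | ozonide, ethyl 2,4,4-trimethyl-7,8,9-trioxabicyclo[4.2.1]non-2-ene-3-carboxylate (racemic, one enantiomer drawn) | CCOC(=O)C1=C(C)[C@H]2OO[C@H](O2)CC1(C)C | intermediate (not isolated)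
3 | ethyl (E)-3-methyl-2-(2-methyl-4-oxobutan-2-yl)-4-oxobut-2-enoate | O=C/C(C)=C(/C(=O)OCC)C(C)(C)CC=O | intermediate
4 | ethyl (3R,4R)-3,4-dihydroxy-2,6,6-trimethylcyclohex-1-ene-1-carboxylate | CCOC(=O)C1=C(C)[C@@H](O)[C@H](O)CC1(C)C | intermediate
5 | ethyl (3R,4R)-3,4-bis[(tert-butyldimethylsilyl)oxy]-2,6,6-trimethylcyclohex-1-ene-1-carboxylate | CCOC(=O)C1=C(C)[C@@H](O[Si](C)(C)C(C)(C)C)[C@H](O[Si](C)(C)C(C)(C)C)CC1(C)C | intermediate
6 | [(3R,4R)-3,4-bis[(tert-butyldimethylsilyl)oxy]-2,6,6-trimethylcyclohex-1-en-1-yl]methanol | OCC1=C(C)[C@@H](O[Si](C)(C)C(C)(C)C)[C@H](O[Si](C)(C)C(C)(C)C)CC1(C)C | intermediate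
7 | (3R,4R)-3,4-bis[(tert-butyldimethylsilyl)oxy]-2,6,6-trimethylcyclohex-1-ene-1-carbaldehyde | O=CC1=C(C)[C@@H](O[Si](C)(C)C(C)(C)C)[C@H](O[Si](C)(C)C(C)(C)C)CC1(C)C | intermediate
8 | ethyl (2E)-4-(diethoxyphosphoryl)-3-methylbut-2-enoate (triethyl 3-methyl-4-phosphonocrotonate) | CCOC(=O)/C=C(\C)CP(=O)(OCC)OCC | starting material
9 | ethyl (2E,4E)-5-[(3R,4R)-3,4-bis[(tert-butyldimethylsilyl)oxy]-2,6,6-trimethylcyclohex-1-en-1-yl]-3-methylpenta-2,4-dienoate | CCOC(=O)/C=C(C)/C=C/C1=C(C)[C@@H](O[Si](C)(C)C(C)(C)C)[C@H](O[Si](C)(C)C(C)(C)C)CC1(C)C | intermediate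
10 | (2E,4E)-5-[(3R,4R)-3,4-bis[(tert-butyldimethylsilyl)oxy]-2,6,6-trimethylcyclohex-1-en-1-yl]-3-methylpenta-2,4-dien-1-ol | OC/C=C(C)/C=C/C1=C(C)[C@@H](O[Si](C)(C)C(C)(C)C)[C@H](O[Si](C)(C)C(C)(C)C)CC1(C)C | intermediate
11 | (3R,4R)-1-[(1E,3E)-5-bromo-3-methylpenta-1,3-dien-1-yl]-3,4-bis[(tert-butyldimethylsilyl)oxy]-2,6,6-trimethylcyclohex-1-ene | BrC/C=C(C)/C=C/C1=C(C)[C@@H](O[Si](C)(C)C(C)(C)C)[C@H](O[Si](C)(C)C(C)(C)C)CC1(C)C | intermediate (not isolated)
12 | {(2E,4E)-5-[(3R,4R)-3,4-bis[(tert-butyldimethylsilyl)oxy]-2,6,6-trimethylcyclohex-1-en-1-yl]-3-methylpenta-2,4-dien-1-yl}triphenylphosphonium bromide | [Br-].c1ccccc1[P+](c1ccccc1)(c1ccccc1)C/C=C(C)/C=C/C1=C(C)[C@@H](O[Si](C)(C)C(C)(C)C)[C@H](O[Si](C)(C)C(C)(C)C)CC1(C)C | intermediate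
13 | pseudoionone, (3E,5E)-6,10-dimethylundeca-3,5,9-trien-2-one | CC(C)=CCC/C(C)=C/C=C/C(C)=O | starting material
14 | (4E,6E)-3,7,11-trimethyldodeca-1,4,6,10-tetraen-3-ol (racemic) | CC(C)=CCC/C(C)=C/C=C/C(C)(O)C=C | intermediate
15 | [(2E,4E,6E)-3,7,11-trimethyldodeca-2,4,6,10-tetraen-1-yl]triphenylphosphonium bromide | CC(C)=CCC/C(C)=C/C=C/C(C)=C/C[P+](c1ccccc1)(c1ccccc1)c1ccccc1.[Br-] | intermediate
16 | (2E,4E,6E)-2,7-dimethylocta-2,4,6-trienedial (C10 dialdehyde) | O=C/C(C)=C/C=C/C=C(C)/C=O | starting material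
17 | (2E,4E,6E,8E,10E,12E,14E)-2,7,11,15,19-pentamethylicosa-2,4,6,8,10,12,14,18-octaenal | CC(C)=CCC/C(C)=C/C=C/C(C)=C/C=C/C(C)=C/C=C/C=C(C)/C=O | intermediate
18 | (3R,4R)-3,4-bis[(tert-butyldimethylsilyl)oxy]-β,ψ-carotene (all-E) | CC(C)=CCC/C(C)=C/C=C/C(C)=C/C=C/C(C)=C/C=C/C=C(C)/C=C/C=C(C)/C=C/C1=C(C)[C@@H](O[Si](C)(C)C(C)(C)C)[C@H](O[Si](C)(C)C(C)(C)C)CC1(C)C | intermediate
19 | (3R,4R)-β,ψ-carotene-3,4-diol (all-E), CNP0310445.1 | CC(C)=CCC/C(C)=C/C=C/C(C)=C/C=C/C(C)=C/C=C/C=C(C)/C=C/C=C(C)/C=C/C1=C(C)[C@@H](O)[C@H](O)CC1(C)C | target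

**Step count**

Total: 13 steps. Longest linear sequence: 10 steps (steps 1–8, 12, 13 from ethyl safranate); the acyclic half adds a three-step branch (steps 9–11).

**Steps most likely to fail**

1. Step 2, the only step beyond known chemistry. The ligand may not discriminate the two faces of the C4 ketyl well enough. The ketyl may also be diverted into intermolecular coupling or reduction of the C5=C6 bond, or the dialdehyde may close by Lewis-acid-promoted aldol reaction before it is reduced. The fallback uses known chemistry, sets out from 1 and avoids the dialdehyde altogether.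
   - Jacobsen–Katsuki epoxidation of the cis-disubstituted C3=C4 bond should give the vinyl epoxide ethyl (1S,6R)-2,4,4-trimethyl-7-oxabicyclo[4.1.0]hept-2-ene-3-carboxylate F1. Conditions: (S,S)-(salen)MnCl (the chloride of trivalent manganese with N,N′-bis(3,5-di-tert-butylsalicylidene)cyclohexane-1,2-diamine), NaOCl, 4-phenylpyridine N-oxide, CH2Cl2, 0 °C. The (S,S) antipode is chosen by analogy with cis-alkenes conjugated to an arene and is to be confirmed.
   - Acid-catalysed hydrolysis (HClO4 cat., THF/H2O, 0 °C) should open the epoxide at the allylic C4 with inversion, giving the trans diol and rejoining the route at 4.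

2. Step 8. The trienylic bromide may ionise and lose a proton from C4 (retro-type elimination), or the C9=C10 geometry may scramble. The derived ylide could later expel silanolate from C4 by vinylogous β-elimination. The fallback reverses the polarity of the C11=C12 union and sets out from 10 and 17.
   - Alcohol 10 is oxidised (MnO2, CH2Cl2, rt) to (2E,4E)-5-[(3R,4R)-3,4-bis[(tert-butyldimethylsilyl)oxy]-2,6,6-trimethylcyclohex-1-en-1-yl]-3-methylpenta-2,4-dienal F2.
   - Aldehyde 17 is reduced (NaBH4, EtOH/THF, 0 °C) to (2E,4E,6E,8E,10E,12E,14E)-2,7,11,15,19-pentamethylicosa-2,4,6,8,10,12,14,18-octaen-1-ol F3.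
   - F3 is converted with PPh3·HBr (MeOH/CH2Cl2, rt) into [(2E,4E,6E,8E,10E,12E,14E)-2,7,11,15,19-pentamethylicosa-2,4,6,8,10,12,14,18-octaen-1-yl]triphenylphosphonium bromide F4. This half carries no acid-sensitive group.
   - Wittig reaction of F4 with F2 (NaOMe, CH2Cl2/MeOH; then heptane, 80 °C) rejoins the route at 18.

3. Step 1. Ozone may also attack the tetrasubstituted C5=C6 bond or over-oxidise the product, and the 1,6-dialdehyde may self-condense during isolation. The fallback sets out from 1.
   - Dihydroxylation of the distal alkene (OsO4 cat., N-methylmorpholine N-oxide, acetone/H2O), which is controlled by sterics, should give the racemic cis-diol ethyl rel-(3R,4S)-3,4-dihydroxy-2,6,6-trimethylcyclohex-1-ene-1-carboxylate F5.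
   - Glycol cleavage (NaIO4 on silica, CH2Cl2, rt) under near-neutral, largely anhydrous conditions rejoins the route at 3.

**Further compounds**

F1 | step 2 | ethyl (1S,6R)-2,4,4-trimethyl-7-oxabicyclo[4.1.0]hept-2-ene-3-carboxylate | CCOC(=O)C1=C(C)[C@@H]2O[C@@H]2CC1(C)C
F2 | step 8 | (2E,4E)-5-[(3R,4R)-3,4-bis[(tert-butyldimethylsilyl)oxy]-2,6,6-trimethylcyclohex-1-en-1-yl]-3-methylpenta-2,4-dienal | O=C/C=C(C)/C=C/C1=C(C)[C@@H](O[Si](C)(C)C(C)(C)C)[C@H](O[Si](C)(C)C(C)(C)C)CC1(C)C
F3 | step 8 | (2E,4E,6E,8E,10E,12E,14E)-2,7,11,15,19-pentamethylicosa-2,4,6,8,10,12,14,18-octaen-1-ol | CC(C)=CCC/C(C)=C/C=C/C(C)=C/C=C/C(C)=C/C=C/C=C(C)/CO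
F4 | step 8 | [(2E,4E,6E,8E,10E,12E,14E)-2,7,11,15,19-pentamethylicosa-2,4,6,8,10,12,14,18-octaen-1-yl]triphenylphosphonium bromide | CC(C)=CCC/C(C)=C/C=C/C(C)=C/C=C/C(C)=C/C=C/C=C(C)/C[P+](c1ccccc1)(c1ccccc1)c1ccccc1.[Br-]
F5 | step 1 | ethyl rel-(3R,4S)-3,4-dihydroxy-2,6,6-trimethylcyclohex-1-ene-1-carboxylate (racemic cis-diol, one enantiomer drawn) | CCOC(=O)C1=C(C)[C@@H](O)[C@@H](O)CC1(C)C
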